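**Route in one sentence:** an Ireland–Claisen rearrangement of the chelated enolate of the (S,Z)-allylic α-benzyloxy ester 11 forms the C3–C4 bond and both stereocentres before the lactone ring exists.

## Structural features

The target is a dibenzylbutyrolactone with one γ-butyrolactone ring (O1, C2 carbonyl, C3, C4, C5). C3 carries a tertiary hydroxyl and a 3,4-dihydroxybenzyl group, C4 carries a 3,4-dimethoxybenzyl group, and the two arenes are joined only through the C3–C4 bond and their methylene groups. C3 (S) is fully substituted and stands next to the tertiary centre C4 (S); the hydroxyl is cis to the C4 benzyl group, so the two benzyl groups are trans. The catechol is oxidation-prone and must stay distinguishable from the veratryl ring. The tertiary α-hydroxy lactone opens easily with base, and any precursor with a carbonyl at C3 or C5 makes C4–H acidic. The real difficulty is the C3–C4 bond, which joins a tetrasubstituted oxygenated carbon to a stereocentre with defined relative and absolute configuration. On a preformed ring the last group placed on C3 enters anti to the C4 benzyl group, which fits only one order of events. The feature exploited here is that C2(=O)–C3–C4–C5 is a 1,4-dioxygenated chain: if C5 is read as an alkene carbon, C2 to C5 is a γ,δ-unsaturated acid, the retron of an ester enolate Claisen rearrangement whose new σ bond is exactly C3–C4. The oxygen on C3 then becomes an asset, because it chelates the enolate metal and fixes the enolate geometry.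

## Logic of the disconnections

19 to 18: the three O–benzyl bonds (two phenolic, one on the C3 oxygen) are cut. This hides the catechol and the tertiary alcohol behind one kind of group while the veratryl methyl ethers stay untouched. The forward step must cleave a hindered tertiary benzyl ether without touching the lactone.

18 to 15: the O1–C2 lactone bond is cut and C5–O1 is replaced by a C5=C bond. The ring becomes an open γ,δ-unsaturated acid whose propenyl group is a masked hydroxymethyl. The forward step must cleave one alkene in the presence of three electron-rich arenes and reduce the resulting aldehyde before C4 can epimerise.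

15 to 11: the C3–C4 bond is cut by a retro-[3,3] shift. The hindered bond and both stereocentres are traded for an ester C–O bond, a (Z)-alkene and one remote carbinol stereocentre, and 11 may be a mixture of epimers at its α-carbon. The forward step needs a single enolate geometry, a chair transition state and faithful 1,3-chirality transfer.

11 to 10 and 5: the ester C–O bond is cut. This gives two fragments of similar size, each carrying one arene, and 10 may be racemic. The forward step must esterify with retention at the carbinol carbon and without isomerising the (Z)-alkene.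

5 to 4 to 1 and 2: the (Z)-alkene is taken back to an alkyne and the C(sp)–CH2Ar bond is cut. The only stereocentre of this fragment is bought in 1. The forward steps need C-selective benzylation of an alkynyl metal and a clean cis semihydrogenation.

10 to 9 to 6 and 7: the Cα–CH2Ar bond is cut. This is a simple enolate alkylation with no stereochemical demand, since the new centre is erased in step 6. The forward step must outrun self-condensation of the glycolate enolate.

## Other disconnections considered

Alternative 1: the first idea is to cut C3–CH2Ar and C3–OH on a preformed ring. The enolate of (R)-4-(3,4-dimethoxybenzyl)dihydrofuran-2(3H)-one A1 would be alkylated with 7 to the trans-dibenzyl lactone A2, and the enolate of A2 would then be oxidised. An electrophilic oxidant should approach that enolate anti to the C4 benzyl group and would therefore favour A3, the C3 epimer with OH trans to the C4 benzyl group. A1 also needs its own asymmetric synthesis of several steps, and the two stereocentres are set one after the other, not as a group. The chosen plan sets both in one step and is not mismatched.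

Alternative 2: C3–C4 is cut as an aldol bond. A Cu(OTf)2/bis(oxazoline)-catalysed Mukaiyama addition of silyl ketene thioacetal A5 to arylpyruvate A4 would give adduct A6, followed by thioester reduction and lactonisation. This is short and convergent at the quaternary carbon. However, A4 should be largely enolised into conjugation with its arene, which makes it a sluggish and self-condensing electrophile. In an open transition state the benzyl group of the nucleophile would be expected to avoid the chelate ring, which leads to the C3-epimeric series, and nothing in the substrate enforces the arrangement needed. The chosen plan forms the same bond in a cyclic six-centre transition state with three identifiable control elements.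

Alternative 3: C3–CH2Ar is cut as addition of benzylmagnesium reagent A9 to the α-keto lactone A7. Attack anti to the C4 benzyl group would give the correct relative configuration. However, A7 has an acidic C4–H next to the ketone and should exist mainly as the achiral enol A8, so the C4 configuration cannot be held. The basic reagent A9 would also deprotonate rather than add. The chosen plan never places a carbonyl next to C4 under basic conditions.

Key step: step 6

Remark on the chemistry: the lactone is numbered O1, C2 (C=O), C3 (carbinol), C4, C5; the target is (3S,4S). Compounds 1, 2, 6 and 7 are taken as purchasable.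

## Route

Step 1
Reactants: 1 (S)-but-3-yn-2-ol; 2 4-(bromomethyl)-1,2-dimethoxybenzene (3,4-dimethoxybenzyl bromide)
Product: 4 (S)-5-(3,4-dimethoxyphenyl)pent-3-yn-2-ol, via dimagnesium alkynide alkoxide 3 (not isolated)
Conditions: EtMgBr (2.2 equiv), THF, 0 °C to rt; CuCl (10 mol %), then 2, THF, rt to 45 °C; aq NH4Cl
Reagents that add atoms: none
Why: EtMgBr removes both the O–H and the C(sp)–H proton, and the copper-catalysed coupling of the alkynyl Grignard with the reactive benzylic bromide (sp–sp3 alkylation) should occur at carbon; the carbinol stereocentre is not involved and stays S.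

Step 2
Reactants: 4 (S)-5-(3,4-dimethoxyphenyl)pent-3-yn-2-ol
Product: 5 (S,Z)-5-(3,4-dimethoxyphenyl)pent-3-en-2-ol
Conditions: H2 (1 atm), Pd/CaCO3 poisoned with Pb(OAc)2 (Lindlar type), quinoline, EtOAc, rt, stopped after 1 equiv H2
Reagents that add atoms: none
Why: Lindlar semihydrogenation delivers both hydrogens to one face of the alkyne on the poisoned palladium surface and should give the (Z)-alkene only; no benzyl ether is present in this fragment and the stereocentre is untouched.

Step 3
Reactants: 6 methyl 2-(benzyloxy)acetate; 7 1,2-bis(benzyloxy)-4-(chloromethyl)benzene (3,4-bis(benzyloxy)benzyl chloride)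
Product: 9 methyl 2-(benzyloxy)-3-[3,4-bis(benzyloxy)phenyl]propanoate (racemic), via lithium enolate 8 (not isolated)
Conditions: LiN(iPr)2 (1.1 equiv), THF, −78 °C; then 7, DMPU (4 equiv), −78 to −30 °C
Reagents that add atoms: none
Why: SN2 alkylation of a lithium glycolate enolate by an activated benzylic chloride; the new centre is deliberately racemic because it is erased in step 6.

Step 4
Reactants: 9 methyl 2-(benzyloxy)-3-[3,4-bis(benzyloxy)phenyl]propanoate (racemic)
Product: 10 2-(benzyloxy)-3-[3,4-bis(benzyloxy)phenyl]propanoic acid (racemic)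
Conditions: LiOH·H2O (3 equiv), THF/MeOH/H2O, rt; then 1 M HCl
Reagents that add atoms: lithium hydroxide, [Li+].[OH-]
Why: Ordinary saponification of a methyl ester by acyl substitution; the benzyl ethers are inert to hydroxide and there is no leaving group β to the carboxylate.

Step 5
Reactants: 10 2-(benzyloxy)-3-[3,4-bis(benzyloxy)phenyl]propanoic acid (racemic); 5 (S,Z)-5-(3,4-dimethoxyphenyl)pent-3-en-2-ol
Product: 11 (2S,3Z)-5-(3,4-dimethoxyphenyl)pent-3-en-2-yl (2RS)-2-(benzyloxy)-3-[3,4-bis(benzyloxy)phenyl]propanoate (mixture of the two α-epimers)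
Conditions: DCC (1.2 equiv), DMAP (0.1 equiv), CH2Cl2, 0 °C to rt
Reagents that add atoms: none
Why: Steglich esterification acylates the alcohol oxygen, so the carbinol carbon keeps its S configuration and the (Z)-alkene is not exposed to acid or metal; the epimer mixture at the α-carbon is of no consequence.

Step 6
Reactants: 11 (2S,3Z)-5-(3,4-dimethoxyphenyl)pent-3-en-2-yl (2RS)-2-(benzyloxy)-3-[3,4-bis(benzyloxy)phenyl]propanoate
Product: 15 (2S,3S,4E)-2-(benzyloxy)-2-[3,4-bis(benzyloxy)benzyl]-3-(3,4-dimethoxybenzyl)hex-4-enoic acid, via chelated lithium enolate 12 (not isolated), via silyl ketene acetal 13 (not isolated), via trimethylsilyl ester 14 (not isolated)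
Conditions: LiN(iPr)2 (1.3 equiv), THF, −78 °C; Me3SiCl/Et3N (1:1, 3 equiv), −78 °C to rt, then 45 °C; 1 M HCl work-up
Reagents that add atoms: none
Why: LiN(iPr)2 removes the α-hydrogen of both epimers of 11, and because lithium is held between the enolate oxygen and the benzyloxy oxygen, both epimers should funnel into the single chelated enolate 12 (OLi syn to OBn), which Me3SiCl fixes as the (Z)-silyl ketene acetal 13. On warming, 13 undergoes a concerted suprafacial [3,3]-sigmatropic shift that forms the C3–C4 bond of the target (C2–C3 of 15) and breaks the allylic C–O bond, giving silyl ester 14 and, after acidic work-up, 15; this is the Ireland–Claisen rearrangement in its chelation-controlled α-alkoxy ester form, the closest known cases being allylic esters of O-protected lactic and glycolic acids. No ring is closed in this step: the six atoms meet only in a chair transition state, and the lactone is closed in step 7. The configuration at C4 (C3 of 15, S) is controlled by 1,3-chirality transfer from the (S)-carbinol carbon: with a (Z)-alkene the carbinol methyl group must sit equatorial, because an axial methyl would meet the axial CH2Ar group of the alkene in a 1,3-diaxial clash, so the enolate reaches one alkene face only and the new alkene is E. The configuration at C3 (C2 of 15, S) is controlled by the enolate geometry: in 13 the benzyloxy group is trans to the allylic oxygen and lies equatorial while the catechol-derived benzyl group is axial, and this geometry combined with the (Z)-alkene in a chair places OBn and the C4 benzyl group anti along the acid chain, which is cis on the future lactone (benzyl groups trans). The step needs three selectivities, enolate geometry, chair over boat and faithful chirality transfer; the first is secured by the α-oxygen chelate, the third by the allylic strain of the (Z)-alkene, and the second rests on the usual chair preference of acyclic silyl ketene acetals. The step is also stereoconvergent, since the racemic α-carbon of 10 disappears in 12.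

Step 7
Reactants: 15 (2S,3S,4E)-2-(benzyloxy)-2-[3,4-bis(benzyloxy)benzyl]-3-(3,4-dimethoxybenzyl)hex-4-enoic acid
Product: 18 (3S,4S)-3-(benzyloxy)-3-[3,4-bis(benzyloxy)benzyl]-4-(3,4-dimethoxybenzyl)dihydrofuran-2(3H)-one, via oxo acid 16 (not isolated), via hydroxy acid 17 (not isolated)
Conditions: O3, CH2Cl2/MeOH (3:1), Sudan Red 7B as indicator, −78 °C; NaBH4 (5 equiv), −78 to 0 °C; then 2 M HCl, rt
Reagents that add atoms: ozone, [O-][O+]=O
Why: Ozonolysis should cleave the only C=C bond much faster than it attacks the arenes, NaBH4 reduces the peroxidic intermediates and aldehyde 16 in the cold before C4–H can enolise, and acidification closes hydroxy acid 17 to the lactone by 5-exo-trig acyl substitution; C3 and C4 are not touched and the ring oxygen comes from ozone.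

Step 8
Reactants: 18 (3S,4S)-3-(benzyloxy)-3-[3,4-bis(benzyloxy)benzyl]-4-(3,4-dimethoxybenzyl)dihydrofuran-2(3H)-one
Product: 19 (3S,4S)-3-(3,4-dihydroxybenzyl)-4-(3,4-dimethoxybenzyl)-3-hydroxydihydrofuran-2(3H)-one (target)
Conditions: H2 (1 atm), Pd(OH)2/C (20 wt %), EtOAc/EtOH (1:1), rt, under exclusion of air on work-up
Reagents that add atoms: none
Why: Catalytic hydrogenolysis cleaves the three O–CH2Ph bonds (two aryl benzyl ethers and the tertiary alkyl benzyl ether), while the methyl ethers, the lactone and the C–C benzylic bonds are inert under these neutral conditions; no stereocentre is involved.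

## Compound list

1 | (S)-but-3-yn-2-ol | C[C@H](O)C#C | starting material
2 | 4-(bromomethyl)-1,2-dimethoxybenzene | COc1ccc(CBr)cc1OC | starting material
3 | bromomagnesium (S)-4-(bromomagnesio)but-3-yn-2-olate | C[C@H](O[Mg]Br)C#C[Mg]Br | intermediate (not isolated)
4 | (S)-5-(3,4-dimethoxyphenyl)pent-3-yn-2-ol | C[C@H](O)C#CCc1ccc(OC)c(OC)c1 | intermediate
5 | (S,Z)-5-(3,4-dimethoxyphenyl)pent-3-en-2-ol | C[C@H](O)/C=C\Cc1ccc(OC)c(OC)c1 | intermediate
6 | methyl 2-(benzyloxy)acetate | COC(=O)COCc1ccccc1 | starting material
7 | 1,2-bis(benzyloxy)-4-(chloromethyl)benzene | ClCc1ccc(OCc2ccccc2)c(OCc2ccccc2)c1 | starting material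
8 | lithium enolate of 6 (OLi syn to OBn) | [Li]O/C(OC)=C\OCc1ccccc1 | intermediate (not isolated)
9 | methyl 2-(benzyloxy)-3-[3,4-bis(benzyloxy)phenyl]propanoate (racemic) | COC(=O)C(Cc1ccc(OCc2ccccc2)c(OCc2ccccc2)c1)OCc1ccccc1 | intermediate
10 | 2-(benzyloxy)-3-[3,4-bis(benzyloxy)phenyl]propanoic acid (racemic) | OC(=O)C(Cc1ccc(OCc2ccccc2)c(OCc2ccccc2)c1)OCc1ccccc1 | intermediate
11 | (2S,3Z)-5-(3,4-dimethoxyphenyl)pent-3-en-2-yl (2RS)-2-(benzyloxy)-3-[3,4-bis(benzyloxy)phenyl]propanoate | C[C@H](OC(=O)C(Cc1ccc(OCc2ccccc2)c(OCc2ccccc2)c1)OCc1ccccc1)/C=C\Cc1ccc(OC)c(OC)c1 | intermediate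
12 | chelated lithium enolate of 11 (OLi syn to OBn) | C[C@H](O/C(O[Li])=C(/OCc1ccccc1)Cc1ccc(OCc2ccccc2)c(OCc2ccccc2)c1)/C=C\Cc1ccc(OC)c(OC)c1 | intermediate (not isolated)
13 | (Z)-trimethylsilyl ketene acetal of 11 (OSiMe3 syn to OBn) | C[C@H](O/C(O[Si](C)(C)C)=C(/OCc1ccccc1)Cc1ccc(OCc2ccccc2)c(OCc2ccccc2)c1)/C=C\Cc1ccc(OC)c(OC)c1 | intermediate (not isolated)
14 | trimethylsilyl (2S,3S,4E)-2-(benzyloxy)-2-[3,4-bis(benzyloxy)benzyl]-3-(3,4-dimethoxybenzyl)hex-4-enoate | COc1ccc(C[C@@H](/C=C/C)[C@@](OCc2ccccc2)(Cc2ccc(OCc3ccccc3)c(OCc3ccccc3)c2)C(=O)O[Si](C)(C)C)cc1OC | intermediate (not isolated)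
15 | (2S,3S,4E)-2-(benzyloxy)-2-[3,4-bis(benzyloxy)benzyl]-3-(3,4-dimethoxybenzyl)hex-4-enoic acid | COc1ccc(C[C@@H](/C=C/C)[C@@](OCc2ccccc2)(Cc2ccc(OCc3ccccc3)c(OCc3ccccc3)c2)C(=O)O)cc1OC | intermediate
16 | (2S,3R)-2-(benzyloxy)-2-[3,4-bis(benzyloxy)benzyl]-3-(3,4-dimethoxybenzyl)-4-oxobutanoic acid (descriptor at C3 changes by priority only) | COc1ccc(C[C@@H](C=O)[C@@](OCc2ccccc2)(Cc2ccc(OCc3ccccc3)c(OCc3ccccc3)c2)C(=O)O)cc1OC | intermediate (not isolated)
17 | (2S,3S)-2-(benzyloxy)-2-[3,4-bis(benzyloxy)benzyl]-3-(3,4-dimethoxybenzyl)-4-hydroxybutanoic acid | COc1ccc(C[C@@H](CO)[C@@](OCc2ccccc2)(Cc2ccc(OCc3ccccc3)c(OCc3ccccc3)c2)C(=O)O)cc1OC | intermediate (not isolated)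
18 | (3S,4S)-3-(benzyloxy)-3-[3,4-bis(benzyloxy)benzyl]-4-(3,4-dimethoxybenzyl)dihydrofuran-2(3H)-one | COc1ccc(C[C@H]2COC(=O)[C@]2(OCc3ccccc3)Cc3ccc(OCc4ccccc4)c(OCc4ccccc4)c3)cc1OC | intermediate
19 | (3S,4S)-3-(3,4-dihydroxybenzyl)-4-(3,4-dimethoxybenzyl)-3-hydroxydihydrofuran-2(3H)-one | COc1ccc(C[C@H]2COC(=O)[C@]2(O)Cc2ccc(O)c(O)c2)cc1OC | target

## Step count and risk

Total: 8 steps. Longest linear sequence: 6 steps (1 → 4 → 5 → 11 → 15 → 18 → 19, or equally 6 → 9 → 10 → 11 → 15 → 18 → 19).

**Step 6 (key step).** The most likely failure is leakage through a boat transition state, because the axial benzyl group of the (Z)-alkene lies near the OSiMe3 group in the chair; this would erode the selectivity at C3. Incomplete chelation control of the tetrasubstituted enolate would have the same effect, and the lithium enolate may fragment to a ketene before silylation.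

The fallback sets out from 5 and returns at 18. Alcohol 5 is esterified with (benzyloxy)acetic acid (DCC, DMAP) to (S,Z)-5-(3,4-dimethoxyphenyl)pent-3-en-2-yl 2-(benzyloxy)acetate F1. Its chelation-controlled Ireland–Claisen rearrangement (LiN(iPr)2, Me3SiCl), now asked only to set C4 by chirality transfer, should give (2S,3S,E)-2-(benzyloxy)-3-(3,4-dimethoxybenzyl)hex-4-enoic acid F2. Ozonolysis, NaBH4 and acid as in step 7 give (3S,4S)-3-(benzyloxy)-4-(3,4-dimethoxybenzyl)dihydrofuran-2(3H)-one F3. Deprotonation (LiN(SiMe3)2, THF, −78 °C) gives lithium (S)-3-(benzyloxy)-4-(3,4-dimethoxybenzyl)-4,5-dihydrofuran-2-olate F4, which is alkylated with 7 on the face anti to the C4 benzyl group to give 18. The quaternary centre is then set by the ring and no longer by the acyclic transition state.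

**Step 3.** Self-condensation of the glycolate enolate may compete with a slow alkylation by the benzylic chloride, and some double alkylation is possible.

The fallback sets out from 6 (through 8) and returns at 9. Enolate 8 is added at −78 °C to commercial 3,4-bis(benzyloxy)benzaldehyde, a much faster electrophile, to give methyl 2-(benzyloxy)-3-[3,4-bis(benzyloxy)phenyl]-3-hydroxypropanoate F5 as a diastereomer mixture. Ionic deoxygenation of its electron-rich benzylic hydroxyl (Et3SiH, CF3CO2H, CH2Cl2, 0 °C) gives 9.

**Step 7.** Ozone may over-oxidise the electron-rich arenes or the benzylic ether positions. The intermediate aldehyde may also epimerise at C4 or lose benzyloxide by β-elimination before hydride arrives.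

The fallback sets out from 15 and returns at 18. Acid 15 is methylated (Me3SiCHN2, MeOH/toluene) to methyl (2S,3S,4E)-2-(benzyloxy)-2-[3,4-bis(benzyloxy)benzyl]-3-(3,4-dimethoxybenzyl)hex-4-enoate F6. Lemieux–Johnson cleavage under buffered conditions (K2OsO4·2H2O cat., NaIO4, 2,6-lutidine, dioxane/H2O) gives methyl (2S,3R)-2-(benzyloxy)-2-[3,4-bis(benzyloxy)benzyl]-3-(3,4-dimethoxybenzyl)-4-oxobutanoate F7. NaBH4 in MeOH at 0 °C followed by a trace of TsOH reduces and lactonises F7 to 18.

**Step 1.** Base-induced propargyl to allene isomerisation, O-benzylation of the magnesium alkoxide and Wurtz-type homocoupling of the benzylic bromide may lower the efficiency.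

The fallback sets out from 1 and 2 and returns at 5, bypassing steps 1 and 2, with the alkene geometry fixed before the C–C bond is made. Alcohol 1 is silylated (tBuMe2SiCl, imidazole) to (S)-tert-butyl(but-3-yn-2-yloxy)dimethylsilane F8. Iodination (N-iodosuccinimide, AgNO3 cat.) gives (S)-tert-butyl[(4-iodobut-3-yn-2-yl)oxy]dimethylsilane F9, and diimide reduction (2-nitrobenzenesulfonohydrazide, Et3N) gives (S,Z)-tert-butyl[(4-iodobut-3-en-2-yl)oxy]dimethylsilane F10. Bromide 2 is converted with zinc dust and LiCl in THF into (3,4-dimethoxybenzyl)zinc bromide F11. Negishi coupling of F10 with F11 (Pd(PPh3)4, THF, rt) gives (S,Z)-tert-butyl{[5-(3,4-dimethoxyphenyl)pent-3-en-2-yl]oxy}dimethylsilane F12, which Bu4NF in THF desilylates to 5.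

## Further compounds

F1 | step 6 | (S,Z)-5-(3,4-dimethoxyphenyl)pent-3-en-2-yl 2-(benzyloxy)acetate | C[C@H](OC(=O)COCc1ccccc1)/C=C\Cc1ccc(OC)c(OC)c1
F2 | step 6 | (2S,3S,E)-2-(benzyloxy)-3-(3,4-dimethoxybenzyl)hex-4-enoic acid | COc1ccc(C[C@@H](/C=C/C)[C@H](OCc2ccccc2)C(=O)O)cc1OC
F3 | step 6 | (3S,4S)-3-(benzyloxy)-4-(3,4-dimethoxybenzyl)dihydrofuran-2(3H)-one | COc1ccc(C[C@H]2COC(=O)[C@H]2OCc2ccccc2)cc1OC
F4 | step 6 | lithium (S)-3-(benzyloxy)-4-(3,4-dimethoxybenzyl)-4,5-dihydrofuran-2-olate | COc1ccc(C[C@H]2COC(O[Li])=C2OCc2ccccc2)cc1OC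
F5 | step 3 | methyl 2-(benzyloxy)-3-[3,4-bis(benzyloxy)phenyl]-3-hydroxypropanoate (diastereomer mixture, racemic) | COC(=O)C(OCc1ccccc1)C(O)c1ccc(OCc2ccccc2)c(OCc2ccccc2)c1
F6 | step 7 | methyl (2S,3S,4E)-2-(benzyloxy)-2-[3,4-bis(benzyloxy)benzyl]-3-(3,4-dimethoxybenzyl)hex-4-enoate | COc1ccc(C[C@@H](/C=C/C)[C@@](OCc2ccccc2)(Cc2ccc(OCc3ccccc3)c(OCc3ccccc3)c2)C(=O)OC)cc1OC
F7 | step 7 | methyl (2S,3R)-2-(benzyloxy)-2-[3,4-bis(benzyloxy)benzyl]-3-(3,4-dimethoxybenzyl)-4-oxobutanoate | COc1ccc(C[C@@H](C=O)[C@@](OCc2ccccc2)(Cc2ccc(OCc3ccccc3)c(OCc3ccccc3)c2)C(=O)OC)cc1OC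
F8 | step 1 | (S)-tert-butyl(but-3-yn-2-yloxy)dimethylsilane | C[C@H](O[Si](C)(C)C(C)(C)C)C#C
F9 | step 1 | (S)-tert-butyl[(4-iodobut-3-yn-2-yl)oxy]dimethylsilane | C[C@H](O[Si](C)(C)C(C)(C)C)C#CI
F10 | step 1 | (S,Z)-tert-butyl[(4-iodobut-3-en-2-yl)oxy]dimethylsilane | C[C@H](O[Si](C)(C)C(C)(C)C)/C=C\I
F11 | step 1 | (3,4-dimethoxybenzyl)zinc bromide | COc1ccc(C[Zn]Br)cc1OC
F12 | step 1 | (S,Z)-tert-butyl{[5-(3,4-dimethoxyphenyl)pent-3-en-2-yl]oxy}dimethylsilane | C[C@H](O[Si](C)(C)C(C)(C)C)/C=C\Cc1ccc(OC)c(OC)c1
A1 | alternative 1 | (R)-4-(3,4-dimethoxybenzyl)dihydrofuran-2(3H)-one | COc1ccc(C[C@H]2COC(=O)C2)cc1OC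
A2 | alternative 1 | (3R,4R)-3-[3,4-bis(benzyloxy)benzyl]-4-(3,4-dimethoxybenzyl)dihydrofuran-2(3H)-one | COc1ccc(C[C@H]2COC(=O)[C@@H]2Cc2ccc(OCc3ccccc3)c(OCc3ccccc3)c2)cc1OC
A3 | alternative 1 | (3R,4S)-3-[3,4-bis(benzyloxy)benzyl]-4-(3,4-dimethoxybenzyl)-3-hydroxydihydrofuran-2(3H)-one | COc1ccc(C[C@H]2COC(=O)[C@@]2(O)Cc2ccc(OCc3ccccc3)c(OCc3ccccc3)c2)cc1OC
A4 | alternative 2 | methyl 3-[3,4-bis(benzyloxy)phenyl]-2-oxopropanoate | COC(=O)C(=O)Cc1ccc(OCc2ccccc2)c(OCc2ccccc2)c1
A5 | alternative 2 | (Z)-{[3-(3,4-dimethoxyphenyl)-1-(ethylsulfanyl)prop-1-en-1-yl]oxy}trimethylsilane | CCS/C(O[Si](C)(C)C)=C\Cc1ccc(OC)c(OC)c1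
A6 | alternative 2 | methyl (2S,3R)-2-[3,4-bis(benzyloxy)benzyl]-3-(3,4-dimethoxybenzyl)-4-(ethylsulfanyl)-2-hydroxy-4-oxobutanoate | COc1ccc(C[C@@H](C(=O)SCC)[C@@](O)(Cc2ccc(OCc3ccccc3)c(OCc3ccccc3)c2)C(=O)OC)cc1OC
A7 | alternative 3 | (S)-4-(3,4-dimethoxybenzyl)dihydrofuran-2,3-dione | COc1ccc(C[C@H]2COC(=O)C2=O)cc1OC
A8 | alternative 3 | 4-(3,4-dimethoxybenzyl)-3-hydroxyfuran-2(5H)-one | COc1ccc(CC2=C(O)C(=O)OC2)cc1OC
A9 | alternative 3 | [3,4-bis(benzyloxy)benzyl]magnesium chloride | Cl[Mg]Cc1ccc(OCc2ccccc2)c(OCc2ccccc2)c1
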